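**Retrosynthetic overview**
1. Target 35 is cut at C8–C9 into the C11 aldehyde 14 (ring A plus C7–C8) and the C29 methyl-capped polyenyne 31 (C19–C9≡C10 through C7' plus ring B). In the forward sense one flask does H–Zr addition, C8–C9 bond formation and Oppenauer hydride transfer (a net alkyne hydroacylation), followed by desilylation.
2. Enabling feature: C9 carries only methyl C19 and C10 only H next to the C11=C12 polyene. C9=C10 is therefore the syn H–Zr adduct of a propynyl end group, with Zr steered to C9. C8 is insulated from ring A by the C7 methylene, and its β-oxygen sits on the fully substituted C6, so C8 can enter as a non-conjugated aldehyde.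
3. 31 comes from a Wittig bond C11'=C12' between C15 salt 24 and C14 enynal 29 (C10 dialdehyde 27 plus butynylphosphonate 26). The ring B diene of 24 is made from (R)-α-ionone 15 via the C3' ketone, the kinetic C2' enol triflate and formate reduction.
4. 14 comes from actinol 1: C6–C7 by Negishi–Reformatsky coupling on enol triflate 4, C3–OH-directed epoxidation to set C6–O, then isomerisation of the oxirane to 6-O/C5=C18.
5. Ring order: rings A and B are bought intact and no carbocycle is formed. The only ring closed is the temporary C5–C6 oxirane (step 5), which is opened again in step 8.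

Key step: step 19

Assumption: carotenoid locants are used (ring A C1–C6 with C16–C18, chain C7–C15 and C15'–C7', ring B C1'–C6'). Compounds 1, 5, 15, 16, 25 and 27 are taken as catalogue items, with 1 and 15 as single enantiomers, and all polyene steps run under argon in dim light.

**Step 1**
Reactants: 1 (4R,6R)-4-hydroxy-2,2,6-trimethylcyclohexanone (actinol)
Product: 2 (4R,6R)-4-(tert-butyldimethylsilyloxy)-2,2,6-trimethylcyclohexanone
Conditions: TBSCl, imidazole, DMF, rt
Reagents that add atoms: tert-butyldimethylsilyl chloride, CC(C)(C)[Si](C)(C)Cl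
Why: Silyl ether protection (imidazole-catalysed silylation) masks the C3 hydroxyl against the lithium amide of step 2 and touches no stereocentre.

**Step 2**
Reactants: 2 (4R,6R)-4-(tert-butyldimethylsilyloxy)-2,2,6-trimethylcyclohexanone
Product: 4 (4R)-4-(tert-butyldimethylsilyloxy)-2,6,6-trimethylcyclohex-1-en-1-yl trifluoromethanesulfonate, via lithium enolate 3 (not isolated)
Conditions: LiN(i-Pr)2, THF, −78 to 0 °C; then PhNTf2, 0 °C to rt
Reagents that add atoms: N-phenylbis(trifluoromethanesulfonimide), O=S(=O)(N(c1ccccc1)S(=O)(=O)C(F)(F)F)C(F)(F)F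
Why: Enolate O-sulfonylation (enol triflate synthesis): C1 is quaternary, so deprotonation can occur only at C5 and a single tetrasubstituted C5=C6 enol triflate should result, the C5 stereocentre being given up on purpose while C3 is untouched.

**Step 3**
Reactants: 4 enol triflate; 5 (2-tert-butoxy-2-oxoethyl)zinc chloride
Product: 6 tert-butyl [(4R)-4-(tert-butyldimethylsilyloxy)-2,6,6-trimethylcyclohex-1-en-1-yl]acetate
Conditions: Pd2(dba)3 (2.5 mol %), XPhos (10 mol %), THF, 60 °C
Reagents that add atoms: none
Why: Negishi-type cross-coupling of a Reformatsky zinc enolate with an alkenyl triflate under zerovalent palladium and a bulky biaryl phosphine forms C6–C7 at the hindered ring carbon and leaves C5=C6 in place, because the tetrasubstituted endocyclic alkene is the more stable isomer.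

**Step 4**
Reactants: 6 silyloxy ester
Product: 7 tert-butyl [(4R)-4-hydroxy-2,6,6-trimethylcyclohex-1-en-1-yl]acetate
Conditions: Bu4NF, THF, rt
Reagents that add atoms: none
Why: Fluoride-mediated desilylation frees the C3 hydroxyl, which is needed as the directing group of step 5, and the tert-butyl ester is inert to it.

**Step 5**
Reactants: 7 hydroxy ester
Product: 8 tert-butyl [(1R,4S,6S)-4-hydroxy-2,2,6-trimethyl-7-oxabicyclo[4.1.0]heptan-1-yl]acetate (oxirane oxygen cis to the C3 hydroxyl; 3S,5S,6R)
Conditions: VO(acac)2 (3 mol %), t-BuOOH (decane solution, 1.5 equiv), CH2Cl2, 0 °C to rt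
Reagents that add atoms: tert-butyl hydroperoxide, CC(C)(C)OO
Why: Hydroxyl-directed vanadium-catalysed epoxidation of a homoallylic cyclohexenol: the vanadate ester of the pseudo-axial C3–OH passes the peroxide oxygen to its own face of C5=C6, so C5 (S) and C6 (R) are both set cis to the C3 oxygen.

**Step 6**
Reactants: 8 epoxy hydroxy ester
Product: 9 tert-butyl [(1R,4S,6S)-2,2,6-trimethyl-4-(triethylsilyloxy)-7-oxabicyclo[4.1.0]heptan-1-yl]acetate
Conditions: TESCl, imidazole, CH2Cl2, 0 °C
Reagents that add atoms: chlorotriethylsilane, CC[Si](Cl)(CC)CC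
Why: Silyl ether protection of C3–OH removes the one alkoxide that could later chelate the oxirane oxygen from the C5 side, and imidazole is too weak a base to enolise the ester.

**Step 7**
Reactants: 9 epoxy ester
Product: 10 2-[(1R,4S,6S)-2,2,6-trimethyl-4-(triethylsilyloxy)-7-oxabicyclo[4.1.0]heptan-1-yl]ethanol
Conditions: LiAlH4, Et2O, 0 °C; basic aqueous work-up
Reagents that add atoms: none
Why: Hydride reduction of the ester to the primary alcohol removes the acidic C7 protons that would otherwise trigger E1cB opening of C6–O in step 8, and the tetrasubstituted oxirane is too hindered for hydride attack.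

**Step 8**
Reactants: 10 epoxy alcohol
Product: 12 (1R,4S)-2,2-dimethyl-6-methylidene-4-(triethylsilyloxy)-1-(trimethylsilyloxy)-1-[2-(trimethylsilyloxy)ethyl]cyclohexane, via dilithium dialkoxide 11 (not isolated)
Conditions: LiN(i-Pr)2 (4 equiv), Et2O, 0 °C to reflux; then TMSCl, 0 °C
Reagents that add atoms: chlorotrimethylsilane, C[Si](C)(C)Cl
Why: Base-promoted epoxide to allylic alcohol isomerisation (lithium amide syn-elimination): lithium held between the C8 alkoxide and the oxirane oxygen keeps oxygen on C6 with its configuration, the bulky amide takes the most accessible syn proton from methyl C18 so that C5–O breaks and the exocyclic C5=C18 bond forms, and the chlorosilane quench caps both alkoxides.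

**Step 9**
Reactants: 12 tris-silyl ether
Product: 14 [(1R,4S)-2,2-dimethyl-6-methylidene-4-(triethylsilyloxy)-1-(trimethylsilyloxy)cyclohexyl]acetaldehyde, via alkoxysulfonium chloride 13 (not isolated)
Conditions: (COCl)2, DMSO, CH2Cl2, −78 to −40 °C; then Et3N, −78 °C to 0 °C
Reagents that add atoms: none
Why: Swern oxidation applied directly to a primary trimethylsilyl ether: the activated sulfoxide displaces only the unhindered primary silyl group, so C8 becomes the aldehyde while the secondary triethylsilyl and tertiary trimethylsilyl ethers stay.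

**Step 10**
Reactants: 15 (R)-α-ionone; 16 triethyl phosphonoacetate
Product: 18 ethyl (2E,4E)-3-methyl-5-[(1R)-2,6,6-trimethylcyclohex-2-en-1-yl]penta-2,4-dienoate, via sodium phosphonate anion 17 (not isolated)
Conditions: NaH, THF, 0 °C; then 15, rt to 45 °C; chromatography
Reagents that add atoms: none
Why: Horner–Wadsworth–Emmons olefination of the methyl ketone should give mainly the 9'E dienoate (the 9'Z isomer is removed by chromatography), and the stabilised phosphonate anion is too weak a base to epimerise C6'.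

**Step 11**
Reactants: 18 dienoate
Product: 19 ethyl (2E,4E)-3-methyl-5-[(1R)-2,6,6-trimethyl-4-oxocyclohex-2-en-1-yl]penta-2,4-dienoate
Conditions: Rh2(cap)4 (dirhodium tetracaprolactamate, 1 mol %), 70 % aq t-BuOOH (5 equiv), ClCH2CH2Cl, 40 °C
Reagents that add atoms: tert-butyl hydroperoxide, CC(C)(C)OO
Why: Dirhodium-catalysed allylic C–H oxidation with tert-butyl hydroperoxide attacks the only unhindered ring allylic methylene (C3'), as is known for α-ionone derivatives, the tertiary C6'–H being shielded by the C1' gem-dimethyl group and the side chain.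

**Step 12**
Reactants: 19 oxo dienoate
Product: 21 ethyl (2E,4E)-3-methyl-5-[(1S)-2,6,6-trimethyl-4-(trifluoromethylsulfonyloxy)cyclohexa-2,4-dien-1-yl]penta-2,4-dienoate, via lithium cross-conjugated dienolate 20 (not isolated)
Conditions: LiN(i-Pr)2 (1.05 equiv), THF, −78 °C, slow addition of 19; then Comins reagent, −78 °C
Reagents that add atoms: N-(5-chloropyridin-2-yl)bis(trifluoromethanesulfonimide), O=S(=O)(C(F)(F)F)N(c1ccc(Cl)cn1)S(=O)(=O)C(F)(F)F
Why: Kinetic enolate formation and O-triflation: the lithium amide bound to the C3' carbonyl reaches only the α' protons at C2', and the cross-conjugated dienolate is trapped at −78 °C before proton exchange can reach the vinylogous C6'–H, so the C6' configuration is kept (the descriptor changes to S by priority only).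

**Step 13**
Reactants: 21 dienyl triflate
Product: 22 ethyl (2E,4E)-3-methyl-5-[(1S)-2,6,6-trimethylcyclohexa-2,4-dien-1-yl]penta-2,4-dienoate
Conditions: Pd(OAc)2 (5 mol %), PPh3 (10 mol %), HCO2H (2 equiv), Et3N (3 equiv), DMF, 50 °C
Reagents that add atoms: none
Why: Palladium-catalysed formate reduction of an alkenyl triflate (oxidative addition, decarboxylation of the palladium formate, C–H reductive elimination) replaces OTf by H with the C2'=C3'–C4'=C5' diene fixed where the enolate put it, and Et3N is too weak a base to touch C6'–H.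

**Step 14**
Reactants: 22 diene ester
Product: 23 (2E,4E)-3-methyl-5-[(1S)-2,6,6-trimethylcyclohexa-2,4-dien-1-yl]penta-2,4-dien-1-ol
Conditions: i-Bu2AlH (2.2 equiv), CH2Cl2, −78 °C; aqueous tartrate work-up
Reagents that add atoms: none
Why: 1,2-Reduction of the dienoate ester by the aluminium hydride gives the allylic alcohol without touching the alkenes or C6'.

**Step 15**
Reactants: 23 C15 dienol
Product: 24 {(2E,4E)-3-methyl-5-[(1S)-2,6,6-trimethylcyclohexa-2,4-dien-1-yl]penta-2,4-dien-1-yl}triphenylphosphonium bromide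
Conditions: PPh3·HBr, MeOH, rt
Reagents that add atoms: triphenylphosphine hydrobromide, [Br-].[PH+](c1ccccc1)(c1ccccc1)c1ccccc1
Why: SN1-type phosphonium salt formation, the standard way to C15 Wittig salts: the weakly acidic phosphonium bromide ionises only the pentadienylic alcohol and the phosphine captures the cation at the unhindered C11' terminus faster than C6'–H can be lost.

**Step 16**
Reactants: 25 1-bromobut-2-yne
Product: 26 diethyl but-2-yn-1-ylphosphonate
Conditions: P(OEt)3, neat, 120 °C
Reagents that add atoms: triethyl phosphite, CCOP(OCC)OCC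
Why: Michaelis–Arbuzov reaction of a reactive propargylic bromide gives the phosphonate with distillative loss of bromoethane.

**Step 17**
Reactants: 26 butynylphosphonate; 27 (2E,4E,6E)-2,7-dimethylocta-2,4,6-trienedial
Product: 29 (2E,4E,6E,8E)-2,7-dimethyldodeca-2,4,6,8-tetraen-10-ynal, via lithiated phosphonate 28 (not isolated)
Conditions: LiN(SiMe3)2, THF, −78 °C; then 27 (3 equiv), −78 to 0 °C
Reagents that add atoms: none
Why: Horner–Wadsworth–Emmons olefination with a propargylic phosphonate is E-selective for C11=C12, and the excess of the symmetrical dialdehyde holds the reaction at mono-olefination.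

**Step 18**
Reactants: 24 C15 phosphonium bromide; 29 C14 enynal
Product: 31 (1E,3E,5E,7E,9E,11E,13E)-3,7,12-trimethyl-1-[(1S)-2,6,6-trimethylcyclohexa-2,4-dien-1-yl]heptadeca-1,3,5,7,9,11,13-heptaen-15-yne, via phosphonium ylide 30 (not isolated)
Conditions: NaOMe, MeOH/CH2Cl2, 0 °C to rt, dark; then EtOH, 75 °C (11'Z to E equilibration), crystallisation
Reagents that add atoms: none
Why: Wittig olefination forms C11'=C12' as in standard C15 plus aldehyde carotenoid couplings, methoxide is consumed by the far more acidic phosphonium salt so C6'–H is spared, and mild heating moves the unhindered 11'Z isomer to all-E.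

**Step 19**
Reactants: 31 C29 polyenyne; 14 C11 aldehyde
Product: 34 3-O-triethylsilyl-6-O-trimethylsilyl ether of 35, via alkenylzirconocene chloride 32 (not isolated), via zirconium alkoxide 33 (not isolated)
Conditions: 31 (1.2 equiv), Cp2Zr(H)Cl (1.2 equiv), THF, rt, dark; then 14 (1.0 equiv), ZnBr2 (20 mol %), rt; then t-BuCHO (4 equiv), rt to 35 °C; aq NaHCO3
Reagents that add atoms: none
Why: Cp2Zr(H)Cl adds H–Zr syn across the one alkyne of 31 and places zirconium on C9, the carbon that bears only methyl C19 while C10 bears the whole polyenyl arm, which fixes the 9E geometry in 32. With catalytic ZnBr2 the alkenyl group of 32 is handed to the C8 aldehyde of 14 with retention at C9 (C8–C9 bond, alkoxide 33), and pivalaldehyde then accepts the C8 hydride through a six-membered Oppenauer transition state on the same metal alkoxide, driven by formation of the conjugated octaenone 34. The closest known reaction type is the zinc-halide-catalysed addition of alkenylzirconocene chlorides to aldehydes, which with surplus aldehyde runs on to the E-enone by Oppenauer oxidation; the net change is a hydroacylation of the alkyne. No ring is closed, and the only new stereocentre, the C8 carbinol of 33, is erased in the same flask, so it needs no control. Chemoselectivity for the alkyne over the seven chain alkenes and the ring B diene rests on the much faster hydrozirconation of alkynes than of di- and trisubstituted conjugated alkenes, and the C5=C18 methylene of 14 is safe because no Zr–H is left when 14 is added. The alkenyl zirconium and zinc species are not basic, so the doubly allylic C6'–H, the C7 protons and the C6 silyloxy group (no E1cB loss, no retro-aldol) are left alone.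

**Step 20**
Reactants: 34 bis-silyl ether
Product: 35 (3S,6R,6'S)-3,6-dihydroxy-7,8-dihydro-2',3'-didehydro-γ,ε-caroten-8-one (target)
Conditions: HF·pyridine, pyridine, THF, 0 °C, dark
Reagents that add atoms: none
Why: Fluoride-mediated desilylation under pyridine-buffered conditions removes the labile secondary triethylsilyl and tertiary trimethylsilyl ethers without base, so the β-hydroxy ketone cannot undergo retro-aldol cleavage and no stereocentre is touched.

**Compound list**
1 | (4R,6R)-4-hydroxy-2,2,6-trimethylcyclohexanone (actinol) | C[C@@H]1C[C@@H](O)CC(C)(C)C1=O | starting material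
2 | (4R,6R)-4-(tert-butyldimethylsilyloxy)-2,2,6-trimethylcyclohexanone | C[C@@H]1C[C@@H](O[Si](C)(C)C(C)(C)C)CC(C)(C)C1=O | intermediate
3 | lithium enolate of 2 | CC1=C([O-])C(C)(C)C[C@H](O[Si](C)(C)C(C)(C)C)C1.[Li+] | intermediate
4 | (4R)-4-(tert-butyldimethylsilyloxy)-2,6,6-trimethylcyclohex-1-en-1-yl trifluoromethanesulfonate | CC1=C(OS(=O)(=O)C(F)(F)F)C(C)(C)C[C@H](O[Si](C)(C)C(C)(C)C)C1 | intermediate
5 | (2-tert-butoxy-2-oxoethyl)zinc chloride | Cl[Zn]CC(=O)OC(C)(C)C | starting material
6 | tert-butyl [(4R)-4-(tert-butyldimethylsilyloxy)-2,6,6-trimethylcyclohex-1-en-1-yl]acetate | CC1=C(CC(=O)OC(C)(C)C)C(C)(C)C[C@H](O[Si](C)(C)C(C)(C)C)C1 | intermediate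
7 | tert-butyl [(4R)-4-hydroxy-2,6,6-trimethylcyclohex-1-en-1-yl]acetate | CC1=C(CC(=O)OC(C)(C)C)C(C)(C)C[C@H](O)C1 | intermediate
8 | tert-butyl [(1R,4S,6S)-4-hydroxy-2,2,6-trimethyl-7-oxabicyclo[4.1.0]heptan-1-yl]acetate | C[C@]12C[C@@H](O)CC(C)(C)[C@@]1(CC(=O)OC(C)(C)C)O2 | intermediate
9 | tert-butyl [(1R,4S,6S)-2,2,6-trimethyl-4-(triethylsilyloxy)-7-oxabicyclo[4.1.0]heptan-1-yl]acetate | C[C@]12C[C@@H](O[Si](CC)(CC)CC)CC(C)(C)[C@@]1(CC(=O)OC(C)(C)C)O2 | intermediate
10 | 2-[(1R,4S,6S)-2,2,6-trimethyl-4-(triethylsilyloxy)-7-oxabicyclo[4.1.0]heptan-1-yl]ethanol | C[C@]12C[C@@H](O[Si](CC)(CC)CC)CC(C)(C)[C@@]1(CCO)O2 | intermediate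
11 | dilithium 6,8-dialkoxide of the ring-opened allylic alcohol | C=C1C[C@@H](O[Si](CC)(CC)CC)CC(C)(C)[C@]1([O-])CC[O-].[Li+].[Li+] | intermediate
12 | (1R,4S)-2,2-dimethyl-6-methylidene-4-(triethylsilyloxy)-1-(trimethylsilyloxy)-1-[2-(trimethylsilyloxy)ethyl]cyclohexane | C=C1C[C@@H](O[Si](CC)(CC)CC)CC(C)(C)[C@]1(O[Si](C)(C)C)CCO[Si](C)(C)C | intermediate
13 | C8 alkoxydimethylsulfonium chloride | C=C1C[C@@H](O[Si](CC)(CC)CC)CC(C)(C)[C@]1(O[Si](C)(C)C)CCO[S+](C)C.[Cl-] | intermediate
14 | [(1R,4S)-2,2-dimethyl-6-methylidene-4-(triethylsilyloxy)-1-(trimethylsilyloxy)cyclohexyl]acetaldehyde | C=C1C[C@@H](O[Si](CC)(CC)CC)CC(C)(C)[C@]1(O[Si](C)(C)C)CC=O | intermediate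
15 | (R)-α-ionone | CC(=O)/C=C/[C@H]1C(C)=CCCC1(C)C | starting material
16 | triethyl phosphonoacetate | CCOC(=O)CP(=O)(OCC)OCC | starting material
17 | sodium salt of 16 | CCOC(=O)[CH-]P(=O)(OCC)OCC.[Na+] | intermediate
18 | ethyl (2E,4E)-3-methyl-5-[(1R)-2,6,6-trimethylcyclohex-2-en-1-yl]penta-2,4-dienoate | CCOC(=O)/C=C(C)/C=C/[C@H]1C(C)=CCCC1(C)C | intermediate
19 | ethyl (2E,4E)-3-methyl-5-[(1R)-2,6,6-trimethyl-4-oxocyclohex-2-en-1-yl]penta-2,4-dienoate | CCOC(=O)/C=C(C)/C=C/[C@H]1C(C)=CC(=O)CC1(C)C | intermediate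
20 | lithium cross-conjugated dienolate of 19 | CCOC(=O)/C=C(C)/C=C/[C@H]1C(C)=CC([O-])=CC1(C)C.[Li+] | intermediate
21 | ethyl (2E,4E)-3-methyl-5-[(1S)-2,6,6-trimethyl-4-(trifluoromethylsulfonyloxy)cyclohexa-2,4-dien-1-yl]penta-2,4-dienoate | CCOC(=O)/C=C(C)/C=C/[C@H]1C(C)=CC(OS(=O)(=O)C(F)(F)F)=CC1(C)C | intermediate
22 | ethyl (2E,4E)-3-methyl-5-[(1S)-2,6,6-trimethylcyclohexa-2,4-dien-1-yl]penta-2,4-dienoate | CCOC(=O)/C=C(C)/C=C/[C@H]1C(C)=CC=CC1(C)C | intermediate
23 | (2E,4E)-3-methyl-5-[(1S)-2,6,6-trimethylcyclohexa-2,4-dien-1-yl]penta-2,4-dien-1-ol | OC/C=C(C)/C=C/[C@H]1C(C)=CC=CC1(C)C | intermediate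
24 | {(2E,4E)-3-methyl-5-[(1S)-2,6,6-trimethylcyclohexa-2,4-dien-1-yl]penta-2,4-dien-1-yl}triphenylphosphonium bromide | c1ccccc1[P+](c1ccccc1)(c1ccccc1)C/C=C(C)/C=C/[C@H]1C(C)=CC=CC1(C)C.[Br-] | intermediate
25 | 1-bromobut-2-yne | CC#CCBr | starting material
26 | diethyl but-2-yn-1-ylphosphonate | CC#CCP(=O)(OCC)OCC | intermediate
27 | (2E,4E,6E)-2,7-dimethylocta-2,4,6-trienedial | O=C/C(C)=C/C=C/C=C(C)/C=O | starting material
28 | lithiated 26 | CC#C[CH-]P(=O)(OCC)OCC.[Li+] | intermediate
29 | (2E,4E,6E,8E)-2,7-dimethyldodeca-2,4,6,8-tetraen-10-ynal | CC#C/C=C/C(C)=C/C=C/C=C(C)/C=O | intermediate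
30 | ylide of 24 | c1ccccc1[P+](c1ccccc1)(c1ccccc1)[CH-]/C=C(C)/C=C/[C@H]1C(C)=CC=CC1(C)C | intermediate
31 | (all-E)-3,7,12-trimethyl-1-[(1S)-2,6,6-trimethylcyclohexa-2,4-dien-1-yl]heptadeca-1,3,5,7,9,11,13-heptaen-15-yne | CC#C/C=C/C(C)=C/C=C/C=C(C)/C=C/C=C(C)/C=C/[C@H]1C(C)=CC=CC1(C)C | intermediate
32 | C9 alkenylzirconocene chloride (9E; cyclopentadienyl rings drawn σ-bound) | Cl[Zr](C1C=CC=C1)(C1C=CC=C1)/C(C)=C/C=C/C(C)=C/C=C/C=C(C)/C=C/C=C(C)/C=C/[C@H]1C(C)=CC=CC1(C)C | intermediate
33 | C8 zirconium alkoxide (both C8 epimers) | C=C1C[C@@H](O[Si](CC)(CC)CC)CC(C)(C)[C@]1(O[Si](C)(C)C)CC(O[Zr](Cl)(C2C=CC=C2)C2C=CC=C2)/C(C)=C/C=C/C(C)=C/C=C/C=C(C)/C=C/C=C(C)/C=C/[C@H]1C(C)=CC=CC1(C)C | intermediate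
34 | 3-O-triethylsilyl-6-O-trimethylsilyl ether of 35 | C=C1C[C@@H](O[Si](CC)(CC)CC)CC(C)(C)[C@]1(O[Si](C)(C)C)CC(=O)/C(C)=C/C=C/C(C)=C/C=C/C=C(C)/C=C/C=C(C)/C=C/[C@H]1C(C)=CC=CC1(C)C | intermediate
35 | (3S,6R,6'S)-3,6-dihydroxy-7,8-dihydro-2',3'-didehydro-γ,ε-caroten-8-one | C=C1C[C@@H](O)CC(C)(C)[C@]1(O)CC(=O)/C(C)=C/C=C/C(C)=C/C=C/C=C(C)/C=C/C=C(C)/C=C/[C@H]1C(C)=CC=CC1(C)C | target

**Total step count:** 20. **Longest linear sequence:** 11 (steps 1–9, 19, 20).

**Three steps most likely to fail**

Step 19. Three things could go wrong. Regiocontrol in the H–Zr addition may be incomplete, the hindered α-methyl alkenylzirconocene may add slowly to the aldehyde, or the hydride transfer may stall at the alkoxide stage. The fallback sets out from 31 and separates the three events.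
- 32 is generated as before and quenched with I2 (THF, −78 °C) to give the alkenyl iodide F1, which can be freed of any regioisomer.
- Nozaki–Hiyama–Kishi coupling of F1 with 14 (CrCl2, catalytic NiCl2, DMSO/THF, rt) gives the allylic alcohol F2 as C8 epimers.
- MnO2 (CH2Cl2, rt) oxidises only this polyenylic alcohol, and the route is rejoined at 34.

Step 8. The amide could abstract a proton at C7 or C4 instead of C18, or C6–O could break instead of C5–O. The fallback sets out from 10 and replaces the amide syn-elimination by a hydroxyl-delivered Lewis acid rearrangement.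
- Ti(OiPr)4 (CH2Cl2, rt to 40 °C) is bound by the C8 hydroxyl and carried to the oxirane oxygen.
- The six-membered O8–Ti–O6 chelate survives only if the distal C5–O bond breaks, and an isopropoxide ligand takes a C18 proton to give the diol F3.
- Silylation of both hydroxyls (TMSCl, imidazole, DMF) rejoins the route at 12.

Step 12. Proton exchange between the dienolate and unreacted ketone could reach the vinylogous C6'–H. This would cause loss of configuration at C6' and drift of the double bonds into conjugation. The fallback sets out from 19 and uses no strong base.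
- Luche reduction (NaBH4, CeCl3·7H2O, MeOH, 0 °C) gives the allylic alcohol F4, and either C3' epimer serves.
- Warming with Burgess reagent (benzene, 50 °C) removes water by thermal syn-elimination.
- The only sp3 β-hydrogens next to C3' are those at C2', so the C2'=C3' bond forms and the route is rejoined at 22.

**Further compounds**
F1 | step 19 | (all-E)-C9 alkenyl iodide of the C29 polyene | I/C(C)=C/C=C/C(C)=C/C=C/C=C(C)/C=C/C=C(C)/C=C/[C@H]1C(C)=CC=CC1(C)C
F2 | step 19 | C8 allylic alcohol (both C8 epimers) corresponding to 34 | C=C1C[C@@H](O[Si](CC)(CC)CC)CC(C)(C)[C@]1(O[Si](C)(C)C)CC(O)/C(C)=C/C=C/C(C)=C/C=C/C=C(C)/C=C/C=C(C)/C=C/[C@H]1C(C)=CC=CC1(C)C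
F3 | step 8 | (1R,4S)-1-(2-hydroxyethyl)-2,2-dimethyl-6-methylidene-4-(triethylsilyloxy)cyclohexan-1-ol | C=C1C[C@@H](O[Si](CC)(CC)CC)CC(C)(C)[C@]1(O)CCO
F4 | step 12 | ethyl (2E,4E)-5-[(1R)-4-hydroxy-2,6,6-trimethylcyclohex-2-en-1-yl]-3-methylpenta-2,4-dienoate (C3' epimers) | CCOC(=O)/C=C(C)/C=C/[C@H]1C(C)=CC(O)CC1(C)C
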